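The route rests on cutting the C9–C10 bond of ring B. This leads back to a ring A cyclohexenone (C2 carbonyl, C1=C10 alkene) that carries the C10 methyl, the C4 gem-dimethyl group and a 3-oxobutyl chain (C6–C8, C17) on C5. The key step exploits this enone, whose fully substituted β-carbon C10 lies next to the C5 stereocentre. A [2+2] photocycloaddition of allene builds quaternary C10, with the new C9–C10 bond anti to the C5 chain. The transient C1–C11 bond is then broken by strain-driven retro-Claisen opening, which leaves a two-carbon C9–C11 arm. The precursor is (R)-3,5,5-trimethyl-4-(3-oxobutyl)cyclohex-2-en-1-one, made from α-ionone.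

Key step: step 4

Remark on the chemistry: the target is (2R,5R,9R,10R) in labdane numbering, so the ring stereocentre of (R)-α-ionone becomes C5 unchanged; carbinol centres that are formed only to be reoxidised (in 9 and 15) are carried as epimer mixtures.

Step 1
Reactants: 1 rac-α-ionone, (3E)-4-(2,6,6-trimethylcyclohex-2-en-1-yl)but-3-en-2-one (racemate)
Product: 2 (R)-α-ionone, (3E)-4-[(1R)-2,6,6-trimethylcyclohex-2-en-1-yl]but-3-en-2-one
Conditions: preparative SFC, cellulose tris(3,5-dimethylphenylcarbamate) phase, CO2/i-PrOH, 35 °C; dextrorotatory fraction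
Reagents that add atoms: none
Why: Resolution by chromatography on a chiral stationary phase separates the enantiomers without any bond change, so the ring stereocentre (the future C5) is selected and not made, the (R)-enantiomer being the dextrorotatory one.

Step 2
Reactants: 2 (R)-α-ionone
Product: 3 (R)-dihydro-α-ionone, 4-[(1R)-2,6,6-trimethylcyclohex-2-en-1-yl]butan-2-one
Conditions: [(Ph3P)CuH]6 (0.25 equiv), H2O (3 equiv), benzene, 25 °C
Reagents that add atoms: none
Why: Copper hydride conjugate reduction should deliver hydride 1,4 to the acyclic enone and water protonates the copper enolate, while the isolated trisubstituted ring alkene is inert and the ring stereocentre, no longer vinylogous to a carbonyl, cannot epimerise.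

Step 3
Reactants: 3 (R)-dihydro-α-ionone
Product: 4 (4R)-3,5,5-trimethyl-4-(3-oxobutyl)cyclohex-2-en-1-one
Conditions: Rh2(cap)4 (cap = caprolactamate, 1 mol %), t-BuOOH (70% aq, 5 equiv), K2CO3 (0.5 equiv), CH2Cl2, 25 °C
Reagents that add atoms: tert-butyl hydroperoxide, CC(C)(C)OO
Why: Radical allylic oxidation with tert-butyl hydroperoxide should abstract hydrogen from the only ring allylic methylene and collapse the allylic peroxide to the conjugated enone, the tertiary allylic C–H on the stereocentre being shielded by the gem-dimethyl group and the chain, so the stereocentre is kept.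

Step 4
Reactants: 4 (4R)-3,5,5-trimethyl-4-(3-oxobutyl)cyclohex-2-en-1-one; 5 propadiene (allene)
Product: 6 (1S,5R,6S)-4,4,6-trimethyl-8-methylidene-5-(3-oxobutyl)bicyclo[4.2.0]octan-2-one
Conditions: allene (10 equiv), THF, −78 °C, hν (medium-pressure Hg lamp, uranium-glass filter, λ > 330 nm)
Reagents that add atoms: none
Why: Excitation of the enone (n→π*) and intersystem crossing give the twisted triplet, whose pyramidalised β-carbon C10 bonds to a terminal CH2 of allene to form a triplet 1,4-biradical; after spin inversion the α-keto radical centre C1 couples with the central allene carbon C11. The closest known reaction type is the head-to-head enone–allene [2+2] photocycloaddition of 3-methylcyclohexenones such as isophorone, which gives β,γ-unsaturated methylenecyclobutyl ketones. The cyclobutane C1–C10–C9–C11 is the only ring formed and closes by radical recombination within the biradical on the face that already carries C9, hence with cis fusion to ring A. C10 is controlled by the C5 stereocentre: allylic strain with the C10 methyl and the C4 gem-dimethyl group holds the C5 chain pseudo-axial, so allene should be taken up on the opposite face and the C10 methyl ends cis to C6, as the trans ring fusion of the target requires; C1 follows from the cis ring fusion and is erased in step 5. The step needs this facial selectivity and the head-to-head orientation, which is the normal sense for allene because the excited enone bonds first at its β-carbon; light above 330 nm excites only the enone and leaves the saturated ketone dark, and −78 °C limits secondary photochemistry of the product.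

Step 5
Reactants: 6 methylenecyclobutane photoadduct
Product: 8 methyl 2-[(1S,2R)-1,3,3-trimethyl-5-oxo-2-(3-oxobutyl)cyclohexyl]acetate, via acylcyclobutanone 7 (not isolated)
Conditions: O3, CH2Cl2/MeOH, −78 °C; Me2S; then NaOMe (0.2 equiv), MeOH, 0 °C
Reagents that add atoms: ozone, [O-][O+]=O; methanol, CO
Why: Ozonolysis of the exocyclic alkene should give the strained 2-acylcyclobutanone, to whose four-ring carbonyl methoxide adds and triggers a retro-Claisen fragmentation of C1–C11 with the C2 enolate as leaving group, so that C1 becomes CH2, C11 a methyl ester, and C5 and C10 are untouched.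

Step 6
Reactants: 8 diketo ester
Product: 9 (3R,4R)-3-(2-hydroxyethyl)-4-(3-hydroxybutyl)-3,5,5-trimethylcyclohexan-1-ol (epimers at both secondary carbinols)
Conditions: LiAlH4, THF, 0 °C to 25 °C
Reagents that add atoms: none
Why: Exhaustive hydride reduction with LiAlH4 should convert the ester into the C11 primary alcohol and both ketones into carbinols, whose configurations are irrelevant because they are oxidised again in step 7.

Step 7
Reactants: 9 triol
Product: 10 2-[(1R,2R)-1,3,3-trimethyl-5-oxo-2-(3-oxobutyl)cyclohexyl]acetaldehyde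
Conditions: Dess–Martin periodinane (4 equiv), NaHCO3, CH2Cl2, 25 °C
Reagents that add atoms: none
Why: Dess–Martin oxidation of all three hydroxyl groups should give the aldehyde and both ketones under buffered, non-enolising conditions, which avoids premature aldol reactions of the keto aldehyde.

Step 8
Reactants: 10 diketo aldehyde
Product: 11 (4aR,8aR)-2,5,5,8a-tetramethyl-7-oxo-3,4,4a,5,6,7,8,8a-octahydronaphthalene-1-carbaldehyde
Conditions: piperidine (0.5 equiv), AcOH (0.5 equiv), toluene, 4 Å molecular sieves, 80 °C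
Reagents that add atoms: none
Why: In this amine-catalysed intramolecular aldol condensation the aldehyde should form the enamine fastest, its C9 adds to the C8 ketone in a six-membered closure of ring B and loss of water from the tertiary aldol gives the tetrasubstituted enal; no stereocentre is formed and C5 and C10 already fix the ring fusion.

Step 9
Reactants: 11 keto enal
Product: 12 (4aR,8aR)-2,5,5,8a-tetramethyl-7-oxo-3,4,4a,5,6,7,8,8a-octahydronaphthalene-1-carboxylic acid
Conditions: NaClO2, NaH2PO4, 2-methyl-2-butene, t-BuOH/H2O, 25 °C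
Reagents that add atoms: sodium chlorite, [Na+].[O-]Cl=O
Why: Pinnick oxidation should convert the hindered conjugated aldehyde into the acid without touching the ketone or the alkene, the hypochlorite formed being trapped by the scavenger alkene.

Step 10
Reactants: 12 keto acid
Product: 13 methyl (4aR,8aR)-2,5,5,8a-tetramethyl-7-oxo-3,4,4a,5,6,7,8,8a-octahydronaphthalene-1-carboxylate
Conditions: MeI, K2CO3, DMF, 25 °C
Reagents that add atoms: iodomethane, CI
Why: O-Alkylation of the carboxylate (SN2 on iodomethane) should esterify the hindered acid where acid-catalysed esterification would be slow, and K2CO3 is too weak to enolise the ketone.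

Step 11
Reactants: 13 conjugated keto ester
Product: 14 methyl (1R,4aR,8aR)-5,5,8a-trimethyl-2-methylidene-7-oxodecahydronaphthalene-1-carboxylate
Conditions: LiN(i-Pr)2 (3.2 equiv), THF, −78 to −40 °C; AcOH, THF, −78 °C
Reagents that add atoms: none
Why: In this deconjugative protonation of an ester dienolate the excess amide first forms the C2 ketone enolate and then removes a proton from the C17 methyl, the γ-position syn to the ester carbonyl, and kinetic protonation at the α-carbon C9 from the face opposite the axial C10 methyl should give the exocyclic alkene with H-9 axial and the ester equatorial (9R), as in the known isomerisation of β- to γ-cyclogeranates.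

Step 12
Reactants: 14 β,γ-unsaturated keto ester
Product: 15 (4aR,8R,8aR)-8-(hydroxymethyl)-4,4,8a-trimethyl-7-methylidenedecahydronaphthalen-2-ol (C2 epimers, axial alcohol expected to prevail)
Conditions: LiAlH4, Et2O, 0 °C
Reagents that add atoms: none
Why: LiAlH4 should reduce the ester to the C11 primary alcohol faster than the ester can be reconjugated and also reduces the C2 ketone, mainly by equatorial attack, which does not matter because C2 is reoxidised in step 13.

Step 13
Reactants: 15 diol
Product: 16 (1R,4aR,8aR)-5,5,8a-trimethyl-2-methylidene-7-oxodecahydronaphthalene-1-carbaldehyde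
Conditions: Dess–Martin periodinane (3 equiv), NaHCO3, CH2Cl2, 0 °C to 25 °C
Reagents that add atoms: none
Why: Buffered Dess–Martin oxidation of both hydroxyl groups should give the β,γ-unsaturated aldehyde and the C2 ketone under neutral conditions that neither epimerise C9 nor move the exocyclic double bond into conjugation.

Step 14
Reactants: 16 keto aldehyde
Product: 17 (4aR,8R,8aR)-8-ethenyl-4,4,8a-trimethyl-7-methylidene-octahydronaphthalen-2(1H)-one
Conditions: Ph3PCH3Br (1.3 equiv), KN(SiMe3)2 (1.2 equiv), THF, 0 °C; then 16, −78 to 0 °C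
Reagents that add atoms: methyltriphenylphosphonium bromide, C[P+](c1ccccc1)(c1ccccc1)c1ccccc1.[Br-]
Why: In this Wittig methylenation the non-stabilised ylide should react with the aldehyde far faster than with the C2 ketone, which is flanked by two neopentyl methylene groups, and at low temperature C9, whose equatorial substituent is in any case the thermodynamically preferred one, is not epimerised.

Step 15
Reactants: 17 keto diene
Product: 18 (2R,4aR,8R,8aR)-8-ethenyl-4,4,8a-trimethyl-7-methylidenedecahydronaphthalen-2-ol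
Conditions: Li, NH3 (l), THF, EtOH, −78 °C; NH4Cl
Reagents that add atoms: none
Why: Dissolving-metal reduction of the ketone proceeds through a pyramidal ketyl or carbanion that places oxygen equatorial, away from the syn-axial C10 and C4 methyl groups that would steer hydride reagents to the axial epimer, so the equatorial (2R) alcohol of the target should be set while the isolated alkenes stay inert.

Step 16
Reactants: 19 tert-butyldimethyl(prop-2-yn-1-yloxy)silane
Product: 20 methyl 4-[(tert-butyldimethylsilyl)oxy]but-2-ynoate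
Conditions: n-BuLi, THF, −78 °C; ClCO2Me, −78 to 0 °C
Reagents that add atoms: methyl chloroformate, COC(=O)Cl
Why: Deprotonation of the terminal alkyne and C-acylation of the lithium acetylide with the chloroformate should give the ynoate.

Step 17
Reactants: 20 silyloxy ynoate
Product: 21 methyl (2E)-4-[(tert-butyldimethylsilyl)oxy]-2-(tributylstannyl)but-2-enoate
Conditions: Bu3SnH, Pd(PPh3)4 (2 mol %), THF, 0 °C to 25 °C
Reagents that add atoms: tributyltin hydride, CCCC[SnH](CCCC)CCCC
Why: Palladium-catalysed hydrostannation adds H and Sn syn across the alkynoate with tin at the carbon α to the ester, which should set the alkene geometry with the ester and the silyloxymethyl group cis.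

Step 18
Reactants: 21 stannyl enoate
Product: 22 (2E)-4-[(tert-butyldimethylsilyl)oxy]-2-(tributylstannyl)but-2-en-1-ol
Conditions: i-Bu2AlH (2.5 equiv), CH2Cl2, −78 to 0 °C
Reagents that add atoms: none
Why: i-Bu2AlH should reduce the conjugated ester to the allylic alcohol without touching the vinyl–tin bond or the silyl ether, so the geometry set in step 17 is kept.

Step 19
Reactants: 22 stannyl allylic alcohol
Product: 23 (2E)-4-[(tert-butyldimethylsilyl)oxy]-2-iodobut-2-en-1-ol
Conditions: I2, CH2Cl2, 0 °C
Reagents that add atoms: iodine, II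
Why: Iododestannylation is an electrophilic ipso substitution of the vinylstannane and should proceed with retention of the alkene geometry.

Step 20
Reactants: 18 hydroxy diene; 23 vinyl iodide
Product: 25 (2Z)-4-[(tert-butyldimethylsilyl)oxy]-2-{2-[(1R,4aR,7R,8aR)-7-hydroxy-5,5,8a-trimethyl-2-methylidenedecahydronaphthalen-1-yl]ethyl}but-2-en-1-ol, via trialkylborane 24 (not isolated)
Conditions: BH3·THF, 2-methyl-2-butene, THF, 0 °C (disiamylborane, 2.5 equiv); 18, 0 to 25 °C; then 23, PdCl2(dppf) (5 mol %), 3 M NaOH (aq), THF, 60 °C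
Reagents that add atoms: none
Why: In this B-alkyl Suzuki–Miyaura coupling disiamylborane should hydroborate the terminal vinyl group much faster than the hindered 1,1-disubstituted exocyclic methylene (the C2 hydroxyl only consumes one equivalent as a borinate), and the primary alkyl group is transferred selectively to palladium after oxidative addition of the vinyl iodide, which couples with retention of geometry to give the Z alkene; no stereocentre is formed.

Step 21
Reactants: 25 silyloxy diol
Product: 26 (2Z)-4-[(tert-butyldimethylsilyl)oxy]-2-{2-[(1R,4aR,7R,8aR)-7-hydroxy-5,5,8a-trimethyl-2-methylidenedecahydronaphthalen-1-yl]ethyl}but-2-en-1-yl acetate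
Conditions: AcCl (1.1 equiv), 2,4,6-collidine, CH2Cl2, −78 °C
Reagents that add atoms: acetyl chloride, CC(Cl)=O
Why: Acylation with acetyl chloride and the hindered base 2,4,6-collidine at low temperature should discriminate strongly in favour of the primary allylic hydroxyl over the secondary C2 hydroxyl.

Step 22
Reactants: 26 silyloxy acetate
Product: 27 (2Z)-4-hydroxy-2-{2-[(1R,4aR,7R,8aR)-7-hydroxy-5,5,8a-trimethyl-2-methylidenedecahydronaphthalen-1-yl]ethyl}but-2-en-1-yl acetate
Conditions: HF·pyridine, pyridine, THF, 0 °C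
Reagents that add atoms: none
Why: Fluoride-mediated desilylation with buffered HF·pyridine should remove the primary allylic silyl ether without cleaving or shifting the acetate and without acid-induced isomerisation of the exocyclic alkene.

Step 23
Reactants: 27 diol acetate
Product: 29 (2Z)-3-(acetoxymethyl)-5-[(1R,4aR,7R,8aR)-7-hydroxy-5,5,8a-trimethyl-2-methylidenedecahydronaphthalen-1-yl]pent-2-enoic acid (CNP0292310.1), via enal 28 (not isolated)
Conditions: TEMPO (10 mol %), PhI(OAc)2 (1.1 equiv), CH2Cl2, 25 °C; then NaClO2, NaH2PO4, 2-methyl-2-butene, t-BuOH/H2O, 0 to 25 °C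
Reagents that add atoms: sodium chlorite, [Na+].[O-]Cl=O
Why: Oxoammonium oxidation (TEMPO with PhI(OAc)2) should be selective for the primary allylic alcohol over the secondary C2 hydroxyl without isomerising the Z enal, and the Pinnick oxidation then gives the acid under mildly acidic conditions that leave the acetate, the secondary alcohol and both alkenes untouched.

Compound list
1 | rac-α-ionone, (3E)-4-(2,6,6-trimethylcyclohex-2-en-1-yl)but-3-en-2-one | CC(=O)/C=C/C1C(C)=CCCC1(C)C | starting material
2 | (R)-α-ionone, (3E)-4-[(1R)-2,6,6-trimethylcyclohex-2-en-1-yl]but-3-en-2-one | CC(=O)/C=C/[C@H]1C(C)=CCCC1(C)C | intermediate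
3 | (R)-dihydro-α-ionone, 4-[(1R)-2,6,6-trimethylcyclohex-2-en-1-yl]butan-2-one | CC(=O)CC[C@H]1C(C)=CCCC1(C)C | intermediate
4 | (4R)-3,5,5-trimethyl-4-(3-oxobutyl)cyclohex-2-en-1-one | CC(=O)CC[C@H]1C(C)=CC(=O)CC1(C)C | intermediate
5 | propadiene (allene) | C=C=C | starting material
6 | (1S,5R,6S)-4,4,6-trimethyl-8-methylidene-5-(3-oxobutyl)bicyclo[4.2.0]octan-2-one | C=C1C[C@@]2(C)[C@H](CCC(C)=O)C(C)(C)CC(=O)[C@@H]12 | intermediate
7 | (1R,5R,6S)-4,4,6-trimethyl-5-(3-oxobutyl)bicyclo[4.2.0]octane-2,8-dione (not isolated) | O=C1C[C@@]2(C)[C@H](CCC(C)=O)C(C)(C)CC(=O)[C@@H]12 | intermediate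
8 | methyl 2-[(1S,2R)-1,3,3-trimethyl-5-oxo-2-(3-oxobutyl)cyclohexyl]acetate | COC(=O)C[C@]1(C)CC(=O)CC(C)(C)[C@H]1CCC(C)=O | intermediate
9 | (3R,4R)-3-(2-hydroxyethyl)-4-(3-hydroxybutyl)-3,5,5-trimethylcyclohexan-1-ol (carbinol epimers) | OCC[C@]1(C)CC(O)CC(C)(C)[C@H]1CCC(C)O | intermediate
10 | 2-[(1R,2R)-1,3,3-trimethyl-5-oxo-2-(3-oxobutyl)cyclohexyl]acetaldehyde | O=CC[C@]1(C)CC(=O)CC(C)(C)[C@H]1CCC(C)=O | intermediate
11 | (4aR,8aR)-2,5,5,8a-tetramethyl-7-oxo-3,4,4a,5,6,7,8,8a-octahydronaphthalene-1-carbaldehyde | CC1=C(C=O)[C@]2(C)CC(=O)CC(C)(C)[C@H]2CC1 | intermediate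
12 | (4aR,8aR)-2,5,5,8a-tetramethyl-7-oxo-3,4,4a,5,6,7,8,8a-octahydronaphthalene-1-carboxylic acid | CC1=C(C(=O)O)[C@]2(C)CC(=O)CC(C)(C)[C@H]2CC1 | intermediate
13 | methyl (4aR,8aR)-2,5,5,8a-tetramethyl-7-oxo-3,4,4a,5,6,7,8,8a-octahydronaphthalene-1-carboxylate | CC1=C(C(=O)OC)[C@]2(C)CC(=O)CC(C)(C)[C@H]2CC1 | intermediate
14 | methyl (1R,4aR,8aR)-5,5,8a-trimethyl-2-methylidene-7-oxodecahydronaphthalene-1-carboxylate | C=C1CC[C@@H]2C(C)(C)CC(=O)C[C@@]2(C)[C@@H]1C(=O)OC | intermediate
15 | (4aR,8R,8aR)-8-(hydroxymethyl)-4,4,8a-trimethyl-7-methylidenedecahydronaphthalen-2-ol (C2 epimers) | C=C1CC[C@@H]2C(C)(C)CC(O)C[C@@]2(C)[C@@H]1CO | intermediate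
16 | (1R,4aR,8aR)-5,5,8a-trimethyl-2-methylidene-7-oxodecahydronaphthalene-1-carbaldehyde | C=C1CC[C@@H]2C(C)(C)CC(=O)C[C@@]2(C)[C@@H]1C=O | intermediate
17 | (4aR,8R,8aR)-8-ethenyl-4,4,8a-trimethyl-7-methylidene-octahydronaphthalen-2(1H)-one | C=C1CC[C@@H]2C(C)(C)CC(=O)C[C@@]2(C)[C@@H]1C=C | intermediate
18 | (2R,4aR,8R,8aR)-8-ethenyl-4,4,8a-trimethyl-7-methylidenedecahydronaphthalen-2-ol | C=C1CC[C@@H]2C(C)(C)C[C@@H](O)C[C@@]2(C)[C@@H]1C=C | intermediate
19 | tert-butyldimethyl(prop-2-yn-1-yloxy)silane | C#CCO[Si](C)(C)C(C)(C)C | starting material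
20 | methyl 4-[(tert-butyldimethylsilyl)oxy]but-2-ynoate | COC(=O)C#CCO[Si](C)(C)C(C)(C)C | intermediate
21 | methyl (2E)-4-[(tert-butyldimethylsilyl)oxy]-2-(tributylstannyl)but-2-enoate | COC(=O)/C(=C\CO[Si](C)(C)C(C)(C)C)[Sn](CCCC)(CCCC)CCCC | intermediate
22 | (2E)-4-[(tert-butyldimethylsilyl)oxy]-2-(tributylstannyl)but-2-en-1-ol | OC/C(=C\CO[Si](C)(C)C(C)(C)C)[Sn](CCCC)(CCCC)CCCC | intermediate
23 | (2E)-4-[(tert-butyldimethylsilyl)oxy]-2-iodobut-2-en-1-ol | OC/C(I)=C\CO[Si](C)(C)C(C)(C)C | intermediate
24 | C12 bis(3-methylbutan-2-yl)boryl derivative of 18 with the C2 oxygen as bis(3-methylbutan-2-yl)borinate (not isolated) | C=C1CC[C@@H]2C(C)(C)C[C@@H](OB(C(C)C(C)C)C(C)C(C)C)C[C@@]2(C)[C@@H]1CCB(C(C)C(C)C)C(C)C(C)C | intermediate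
25 | (2Z)-4-[(tert-butyldimethylsilyl)oxy]-2-{2-[(1R,4aR,7R,8aR)-7-hydroxy-5,5,8a-trimethyl-2-methylidenedecahydronaphthalen-1-yl]ethyl}but-2-en-1-ol | C=C1CC[C@@H]2C(C)(C)C[C@@H](O)C[C@@]2(C)[C@@H]1CC/C(CO)=C/CO[Si](C)(C)C(C)(C)C | intermediate
26 | (2Z)-4-[(tert-butyldimethylsilyl)oxy]-2-{2-[(1R,4aR,7R,8aR)-7-hydroxy-5,5,8a-trimethyl-2-methylidenedecahydronaphthalen-1-yl]ethyl}but-2-en-1-yl acetate | C=C1CC[C@@H]2C(C)(C)C[C@@H](O)C[C@@]2(C)[C@@H]1CC/C(COC(C)=O)=C/CO[Si](C)(C)C(C)(C)C | intermediate
27 | (2Z)-4-hydroxy-2-{2-[(1R,4aR,7R,8aR)-7-hydroxy-5,5,8a-trimethyl-2-methylidenedecahydronaphthalen-1-yl]ethyl}but-2-en-1-yl acetate | C=C1CC[C@@H]2C(C)(C)C[C@@H](O)C[C@@]2(C)[C@@H]1CC/C(COC(C)=O)=C/CO | intermediate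
28 | (2Z)-2-{2-[(1R,4aR,7R,8aR)-7-hydroxy-5,5,8a-trimethyl-2-methylidenedecahydronaphthalen-1-yl]ethyl}-4-oxobut-2-en-1-yl acetate (not isolated) | C=C1CC[C@@H]2C(C)(C)C[C@@H](O)C[C@@]2(C)[C@@H]1CC/C(COC(C)=O)=C/C=O | intermediate
29 | (2Z)-3-(acetoxymethyl)-5-[(1R,4aR,7R,8aR)-7-hydroxy-5,5,8a-trimethyl-2-methylidenedecahydronaphthalen-1-yl]pent-2-enoic acid | C=C1CC[C@@H]2C(C)(C)C[C@@H](O)C[C@@]2(C)[C@@H]1CC/C(=C/C(=O)O)COC(C)=O | target

Total step count: 23.
Longest linear sequence: 19 steps (steps 1–15 and 20–23); the vinyl iodide 23 takes 4 steps (16–19).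

Steps most likely to fail

Step 4 (key step). The excited enone may take up allene with poor face discrimination at C10, may close in the head-to-tail sense, or may react so slowly at the congested β-carbon that secondary photoreactions of the β,γ-unsaturated ketone take over. The fallback makes the C9–C10 bond thermally and sets out from 4. Selective ketalisation of the methyl ketone (ethylene glycol, PPTS, benzene, reflux) gives the dioxolane enone F1. Conjugate addition of a vinyl group activated by TMSCl (vinylmagnesium bromide, CuBr·SMe2, TMSCl, THF, −78 °C), anti to the C5 chain, gives the silyl enol ether F2, which is hydrolysed on work-up (aqueous citric acid) to the vinyl ketone F3. Hydroboration with 9-BBN gives the alkylborane F4, which is oxidised without isolation (NaOH, H2O2) to the primary alcohol F5. Dess–Martin oxidation, which also returns any C2 carbinol to the ketone, gives the aldehyde F6, and 1 M HCl in THF removes the dioxolane, so the route is rejoined at 10.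

Step 8. The amine may form the enamine of the methyl ketone instead of that of the aldehyde, so that C7 adds to the aldehyde carbon (C7–C11 closure to an acetylcyclohexene), or the aldol addition at the neopentyl carbon C9 may revert before it dehydrates. The fallback generates the aldehyde enolate regiospecifically and sets out from 10. Aldehyde-selective α-bromination by enamine catalysis (4,4-dibromo-2,6-di-tert-butylcyclohexa-2,5-dienone, catalytic 2,5-diphenylpyrrolidine, CH2Cl2, −40 °C) gives the α-bromo aldehyde F7. SmI2 (THF, −78 °C) cleaves the C–Br bond to a samarium enolate that adds to the C8 ketone in an intramolecular Reformatsky-type aldol addition, giving the ketol F8. Dehydration (MsCl, Et3N, then DBU) rejoins the route at 11.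

Step 20. Transmetalation of the hindered trialkylborane may be slow under aqueous base, so that protodeboronation or reduction of the vinyl iodide competes, or the exocyclic methylene may be hydroborated in part. The fallback makes the C12–C13 bond from a C12 iodide and sets out from 18. The borane 24 is formed as in step 20 and oxidised (NaOH, H2O2) to the diol F9. Appel iodination of the primary hydroxyl (I2, PPh3, imidazole, CH2Cl2, 0 °C) gives the iodide F10. Reductive cross-electrophile coupling with 23 (NiI2, 4,4′-di-tert-butyl-2,2′-bipyridine, Mn, DMPU, 25 °C) rejoins the route at 25.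

Further compounds
F1 | step 4 | (4R)-3,5,5-trimethyl-4-[2-(2-methyl-1,3-dioxolan-2-yl)ethyl]cyclohex-2-en-1-one | CC1(CC[C@H]2C(C)=CC(=O)CC2(C)C)OCCO1
F2 | step 4 | trimethylsilyl enol ether of F3, enol double bond C1=C2 (not isolated) | C=C[C@]1(C)C=C(O[Si](C)(C)C)CC(C)(C)[C@H]1CCC1(C)OCCO1
F3 | step 4 | (3S,4R)-3-ethenyl-3,5,5-trimethyl-4-[2-(2-methyl-1,3-dioxolan-2-yl)ethyl]cyclohexan-1-one | C=C[C@]1(C)CC(=O)CC(C)(C)[C@H]1CCC1(C)OCCO1
F4 | step 4 | 9-{2-[(1R,2R)-1,3,3-trimethyl-2-[2-(2-methyl-1,3-dioxolan-2-yl)ethyl]-5-oxocyclohexyl]ethyl}-9-borabicyclo[3.3.1]nonane (not isolated) | B1(C2CCCC1CCC2)CC[C@]1(C)CC(=O)CC(C)(C)[C@H]1CCC1(C)OCCO1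
F5 | step 4 | (3R,4R)-3-(2-hydroxyethyl)-3,5,5-trimethyl-4-[2-(2-methyl-1,3-dioxolan-2-yl)ethyl]cyclohexan-1-one | OCC[C@]1(C)CC(=O)CC(C)(C)[C@H]1CCC1(C)OCCO1
F6 | step 4 | 2-[(1R,2R)-1,3,3-trimethyl-2-[2-(2-methyl-1,3-dioxolan-2-yl)ethyl]-5-oxocyclohexyl]acetaldehyde | O=CC[C@]1(C)CC(=O)CC(C)(C)[C@H]1CCC1(C)OCCO1
F7 | step 8 | 2-bromo-2-[(1R,2R)-1,3,3-trimethyl-5-oxo-2-(3-oxobutyl)cyclohexyl]acetaldehyde (both epimers at the bromide carbon) | O=CC(Br)[C@]1(C)CC(=O)CC(C)(C)[C@H]1CCC(C)=O
F8 | step 8 | (4aR,8aR)-2-hydroxy-2,5,5,8a-tetramethyl-7-oxodecahydronaphthalene-1-carbaldehyde (epimers at C1 and C2) | O=CC1[C@]2(C)CC(=O)CC(C)(C)[C@H]2CCC1(C)O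
F9 | step 20 | (2R,4aR,8R,8aR)-8-(2-hydroxyethyl)-4,4,8a-trimethyl-7-methylidenedecahydronaphthalen-2-ol | C=C1CC[C@@H]2C(C)(C)C[C@@H](O)C[C@@]2(C)[C@@H]1CCO
F10 | step 20 | (2R,4aR,8R,8aR)-8-(2-iodoethyl)-4,4,8a-trimethyl-7-methylidenedecahydronaphthalen-2-ol | C=C1CC[C@@H]2C(C)(C)C[C@@H](O)C[C@@]2(C)[C@@H]1CCI
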